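## Structural features

The target is an achiral trimer of acylphloroglucinols: three fully substituted benzene rings in a row, joined by two CH2 bridges, with the central ring (butanoyl at C1, hydroxyls at C2, C4, C6) carrying ring A at C3 and ring B at C5. It has no stereocentre, so no stereocentres stand next to each other and the whole problem is regiochemical. Rings A and B are constitutional isomers with the same substituents. In ring B the methoxy group (b6) is para to the ketone (b3); in ring A the methoxy group (a4) is ortho to the ketone (a5) and beside the methyl group (a3). Fragile elements are the seven free phenols (air oxidation, C- versus O-alkylation), the two diarylmethane bridges between electron-rich rings (cleaved or scrambled by acid or base through retro-Friedel–Crafts and quinone methide pathways) and the three enolizable ketones. The ring B pattern follows from methylating the one hydroxyl that is not ortho to the carbonyl, but the ring A pattern cannot be reached that way because its methoxy oxygen is one of the chelated, least reactive hydroxyls. The real difficulty is therefore to tell apart the three oxygens of ring A and to attach two different side rings to one central ring. The key step exploits ring A itself: a2–OH comes from a cyclobutenone carbonyl, a4–OMe from an ynol ether and a6–O from an enol ether, so the three oxygens are distinguished by construction.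

## Logic of the disconnections

34 to 33. The five O–benzyl bonds on the central ring and ring B are cut. Benzyl ethers can be removed last in neutral medium, which spares the acid- and base-labile bridges, and 33 is a lipophilic, non-oxidizable compound. The forward step must leave three aryl ketones and two diarylmethane CH2 groups untouched.

33 to 31. The a5–C(=O) bond is cut. In 31 the carbon a5 is the only ring CH of the whole molecule, so the position of acylation is fixed and the third butanoyl group disappears from all earlier intermediates. The forward step must acylate carbon and not the two free hydroxyls, and must tolerate five benzyl ethers; a nitrile-based Hoesch acylation at 0 °C is chosen for that reason.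

31 to 30. The a6 O–C(CH3)3 bond is cut. The tert-butyl group is the one O-substituent that an ynol ether can deliver and that acid removes without touching the methyl or benzyl ethers. The forward step must keep the released cation away from a5.

30 to 22 and 25. The a2–a3 and a4–a5 bonds are cut, with a1–a2 opened and re-formed in the forward direction. This is where the ring A oxygens are differentiated, and it reduces ring A to a four-membered ring on a side chain plus a three-carbon alkyne. The forward step is a purely thermal cascade whose orientation must be set by the polarization of 25.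

22 to 14 and 19. The two ring bonds that join the C=O carbon to the CH and the sp3 carbon to the alkoxy-bearing carbon are cut, a ketene/ynol ether [2+2] retron. The precursor becomes a propanoic acid, reached through 20 and 21. The forward step must generate a monosubstituted ketene that cycloadds faster than it dimerizes, at a temperature that 19 survives.

14 to 12. Five O–benzyl bonds are cut and the lactone C–O bond is re-formed. All phenol protection is gathered into one operation after the carbon skeleton is complete. The forward step must alkylate oxygen and not carbon on two very electron-rich rings.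

12 to 4 and 9. The bond between the central ring carbon C5 and the bridging CH2 of ring B is cut. The two halves become monomers of similar size, and 9 has only one free ring carbon, so double alkylation is impossible. The forward step must generate a quinone methide from 4 without a by-product that attacks the lactone.

9 to 6 and 7. The bond between central C3 and the side-chain CH2 is cut, together with the lactone C–O bond. The three-carbon acid chain is put on while the central ring is still a monomer, so that no diarylmethane bridge is exposed to the acid catalyst. The forward step must give conjugate addition and not acylation.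

6 to 5, and 4 to 3 to 2 to 1. The aryl–acyl bonds, the methyl–oxygen bond and the aminomethyl C–C bond are cut, leading back to two commercial phenols. The demands are a single C-acylation of each triol and methylation of one hydroxyl out of three in 2.

19 to 17 to 15, and 25 to 23. The alkyne π bonds are cut by retro-elimination, leading to a commercial enol ether and a commercial bromo acetal. The forward steps must be run cold because 19 fragments on warming.

## Other disconnections considered

Alternative 1: The cut removes the a5–acyl and a6–O bonds of ring A and the b3–acyl and b4–O bonds of ring B at once. In the forward step CsF would generate two arynes from the bis(ortho-silylaryl triflate) A1. Each would take up butanoic acid A2 by addition of the carboxylate oxygen at the aryne carbon remote from the neighbouring alkoxy group, followed by capture of the acyl carbon by the aryl anion, giving the penta-benzyl ether A3.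
- In favour: ketone and ortho hydroxyl arrive together, on both side rings, under fluoride and without Lewis or protic acid. On acid exposure and on the number of operations spent on ketone introduction this is better than the chosen plan, which needs steps 1 and 14.
- Against: A1 must carry a silyl group and a triflate on two hexasubstituted rings, and its ring A still needs three differentiated oxygens (benzyloxy, methoxy, triflate), so the central problem is only moved. Both arynes are flanked on both sides, so the orientation rests on distortion by one alkoxy group against steric hindrance. Simple O-arylation of the acid can compete with acyl transfer, and a twofold event multiplies any loss.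
- Comparison: on structure the two plans are equal in protecting the central ring as benzyl ethers. On mechanism the chosen cascade fixes regiochemistry by connectivity, while A3 depends on two selective aryne captures. On step economy the late stage of the alternative is shorter, but the way to A1 is expected to be longer than the way to 22.

Alternative 2: The cut removes the three C–O bonds of the central ring. In the forward step sodium benzyloxide A5 would displace the three fluorides of the trifluoro ketone A4 by nucleophilic aromatic substitution, giving the hepta-benzyl ether A6.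
- In favour: the central ring stays an inert fluoroarene until late, so no free methylene-bridged polyphenol such as 12 is ever handled. On robustness of intermediates this is better than the chosen plan, and one hydrogenolysis finishes the synthesis as in step 15, an equal point.
- Against: only one ketone activates the ring, each alkoxy group introduced deactivates it further, and the positions are flanked by arylmethyl groups, so the third substitution is the slowest. The alkoxide can also enolize three butanoyl groups. A4 already contains ring A with its methoxy group ortho to the ketone, so the differentiation problem must be solved elsewhere.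
- Comparison: the alternative is stronger on the stability of its intermediates. On mechanism it relies on three consecutive substitutions of falling rate against one pericyclic cascade. On step economy it is weaker, because it needs an independent regiodefined synthesis of ring A that the chosen plan obtains in step 12.

Alternative 3: The cut is the C1–C6 bond of the central ring. In the forward step Mg(OMe)2 would make the chain methylene between the butanoyl carbonyl and the C2 carbonyl of the open-chain triketo ester A7 attack the ester carbon, and enolization would aromatize the new ring to give the tetra-benzyl ether A8.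
- In favour: the central ring is made last with its hydroxyls free, so only four benzyl groups remain to be removed, and the placement of its ketone between two hydroxyls arises by itself. On convergence and on protecting-group count this is better than the chosen plan.
- Against: A7 is a 3,5,7-trioxo ester with two bulky arylmethyl groups on specific chain carbons, which is hard to assemble regioselectively. Its cyclization has competing modes (aldol closure to a resorcylate, lactonization to a pyranone) that magnesium chelation must suppress. Ring A again has to be made beforehand with the difficult oxygen pattern.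
- Comparison: on structure the alternative is more convergent. On mechanism it depends on chemoselectivity among several closures, where the chosen cascade has one productive channel. On step economy it is probably no shorter, because the chain synthesis and a separate ring A synthesis are added.

Key step: step 12

Remark on the chemistry: 22 is made and used as the racemate, because its only stereocentre becomes an aromatic carbon in step 12.
Remark on the chemistry: the connectivity of 22 and 30 was traced through the mechanism atom by atom (carbonyl carbon of 22 to a2, its sp3 carbon to a1, its alkoxy carbon to a6) and needs no correction.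
Remark on the chemistry: the lactone of step 5 is assumed to close onto the hydroxyl para to the ketone; closure onto the other neighbouring hydroxyl would lead to the same acid 14 after step 7.
Abbreviation used in names: Ar = 2,4,6-tris(benzyloxy)-3-butanoyl-5-{[2,4-bis(benzyloxy)-3-butanoyl-6-methoxy-5-methylphenyl]methyl}phenyl.

## Route

Step 1
Reactants: 1 2,4,6-trihydroxytoluene
Product: 2 1-(2,4,6-trihydroxy-3-methylphenyl)butan-1-one
Conditions: PrCOCl (1.1 equiv), AlCl3 (3 equiv), PhNO2–CH2Cl2, 0 °C to 40 °C; aq. HCl
Reagents that add atoms: butanoyl chloride, CCCC(=O)Cl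
Why: Friedel–Crafts C-acylation of a phloroglucinol; the two free ring carbons of 1 are equivalent and the first acyl group deactivates the ring toward a second one.

Step 2
Reactants: 2 1-(2,4,6-trihydroxy-3-methylphenyl)butan-1-one
Product: 3 1-(2,6-dihydroxy-4-methoxy-3-methylphenyl)butan-1-one
Conditions: Me2SO4 (1.0 equiv), K2CO3 (1.0 equiv), acetone, rt
Reagents that add atoms: dimethyl sulfate, COS(=O)(=O)OC
Why: Williamson O-methylation; the hydroxyl para to the ketone is the most acidic and the only one not ortho to the carbonyl and so free of chelation, so one equivalent of base and electrophile should methylate it first and give the ring B pattern.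

Step 3
Reactants: 3 1-(2,6-dihydroxy-4-methoxy-3-methylphenyl)butan-1-one
Product: 4 1-{3-[(dimethylamino)methyl]-2,6-dihydroxy-4-methoxy-5-methylphenyl}butan-1-one
Conditions: aq. Me2NH, aq. CH2O, EtOH, 0 °C to rt
Reagents that add atoms: formaldehyde, C=O; dimethylamine, CNC
Why: Phenolic Mannich reaction at the single unsubstituted ring carbon of 3; it installs the future bridging CH2 with a leaving group attached.

Step 4
Reactants: 5 phloroglucinol
Product: 6 1-(2,4,6-trihydroxyphenyl)butan-1-one
Conditions: PrCOCl (1.0 equiv), AlCl3 (3 equiv), PhNO2–CH2Cl2, 0 °C to 40 °C; aq. HCl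
Reagents that add atoms: butanoyl chloride, CCCC(=O)Cl
Why: Friedel–Crafts mono-C-acylation of a symmetrical triol, all three ring positions being equivalent.

Step 5
Reactants: 6 1-(2,4,6-trihydroxyphenyl)butan-1-one; 7 acrylic acid
Product: 9 6-butanoyl-5,7-dihydroxychroman-2-one, via hydroxy acid 8 (not isolated)
Conditions: 7 (1.1 equiv), sulfonic acid resin (Amberlyst 15), toluene, reflux, Dean–Stark
Reagents that add atoms: none
Why: Acid-catalysed hydroarylation (Friedel–Crafts conjugate addition) of acrylic acid by a nucleophilic ring carbon, then lactonization of 8 to the dihydrocoumarin; the acyloxy oxygen of 9 lowers the nucleophilicity of the last free carbon, so a second addition should be slow, and no diarylmethane bridge is yet present to suffer from the acid.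

Step 6
Reactants: 4 1-{3-[(dimethylamino)methyl]-2,6-dihydroxy-4-methoxy-5-methylphenyl}butan-1-one; 9 6-butanoyl-5,7-dihydroxychroman-2-one
Product: 12 6-butanoyl-8-[(3-butanoyl-2,4-dihydroxy-6-methoxy-5-methylphenyl)methyl]-5,7-dihydroxychroman-2-one, via ammonium iodide 10 (not isolated), via ortho-quinone methide 11 (not isolated)
Conditions: 4, MeI (1.05 equiv), THF, rt, then evaporate; 9 (1.5 equiv), iPr2NEt, MeCN, 50 °C
Reagents that add atoms: none
Why: Quaternization makes the amine a leaving group, mild base releases NMe3 and quinone methide 11, and the phenoxide of 9 adds through its only free ring carbon in a Michael-type C-alkylation; trimethylamine, unlike the dimethylamine a free Mannich base would release, cannot open the lactone by aminolysis.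

Step 7
Reactants: 12 6-butanoyl-8-[(3-butanoyl-2,4-dihydroxy-6-methoxy-5-methylphenyl)methyl]-5,7-dihydroxychroman-2-one
Product: 14 3-Ar-propanoic acid, via benzyl ester 13 (not isolated)
Conditions: BnBr (8 equiv), BnOH (2 equiv), Cs2CO3, DMF, 50 °C; then LiOH, THF–MeOH–H2O, 50 °C; aq. HCl
Reagents that add atoms: benzyl bromide, BrCc1ccccc1; lithium hydroxide, [Li+].[OH-]
Why: Benzyl oxide opens the aryl lactone by transesterification and the phenoxide set free is trapped with the four other phenols by Williamson O-benzylation, a cesium counter-ion in a dipolar aprotic solvent favouring O- over C-alkylation; saponification of ester 13 in the same flask gives the acid while ketones and benzyl ethers are untouched.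

Step 8
Reactants: 15 tert-butyl vinyl ether
Product: 17 (Z)-1-bromo-2-tert-butoxyethene, via dibromide 16 (not isolated)
Conditions: Br2, pentane, −78 °C; then Et3N, 0 °C to reflux
Reagents that add atoms: bromine, BrBr
Why: Bromine addition to the enol ether followed by amine-mediated loss of HBr through the ionizable α-bromo ether, the classical entry to 2-bromovinyl ethers; the base keeps the medium non-acidic for the tert-butyl group and the alkene geometry is immaterial for step 9.

Step 9
Reactants: 17 (Z)-1-bromo-2-tert-butoxyethene
Product: 19 tert-butoxyethyne, via sodium acetylide 18 (not isolated)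
Conditions: NaNH2 (2.2 equiv), liq. NH3, −33 °C; NH4Cl; cold pentane extraction, kept below 0 °C
Reagents that add atoms: none
Why: Dehydrobromination of the bromovinyl ether gives the alkoxyalkyne, which the second equivalent of amide holds as acetylide 18 until the ammonium quench; the cold work-up is needed because a tert-butyl ynol ether loses isobutene on warming.

Step 10
Reactants: 14 3-Ar-propanoic acid; 19 tert-butoxyethyne
Product: 22 3-tert-butoxy-4-(ArCH2)cyclobut-2-en-1-one (racemic), via acid chloride 20 (not isolated), via ketene 21 (not isolated)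
Conditions: (COCl)2, cat. DMF, CH2Cl2, 0 °C, then evaporate; 19 (5 equiv), Et3N (slow addition), CH2Cl2, 0 °C to rt
Reagents that add atoms: none
Why: Dehydrochlorination of 20 gives aldoketene 21, which undergoes ketene–ynol ether [2+2] cycloaddition with its carbonyl carbon bonding to the unsubstituted, nucleophilic alkyne carbon, so that tert-butoxy ends at C3 and the arylmethyl group at C4; slow base addition into excess 19 keeps the ketene dilute against dimerization, and the new stereocentre is formed racemic and needs no control.

Step 11
Reactants: 23 2-bromo-1,1-dimethoxypropane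
Product: 25 1-methoxyprop-1-yne, via bromo enol ether 24 (not isolated)
Conditions: NaNH2 (2.2 equiv), liq. NH3, −33 °C; NH4Cl; distil
Reagents that add atoms: none
Why: Twofold base-induced elimination, first methanol from the acetal and then HBr from 24, the standard route from α-halo acetals to ynol ethers; elimination toward the methyl group would converge, because amide equilibrates the allenyl and alkynyl ethers toward the internal alkyne.

Step 12
Reactants: 22 3-tert-butoxy-4-(ArCH2)cyclobut-2-en-1-one; 25 1-methoxyprop-1-yne
Product: 30 3-tert-butoxy-5-methoxy-6-methyl-2-(ArCH2)phenol, via vinylketene 26 (not isolated), via vinylcyclobutenone 27 (not isolated), via dienylketene 28 (not isolated), via cyclohexadienone 29 (not isolated)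
Conditions: 25 (3 equiv), toluene, sealed tube, 80 °C then 110 °C; then K2CO3, MeOH, rt
Reagents that add atoms: none
Why: Heating opens 22 by conrotatory four-electron electrocyclic cleavage of the bond between the carbonyl carbon and the sp3 carbon, the arylmethyl group turning outward, to give vinylketene 26. The electrophilic ketene carbon of 26 bonds to the nucleophilic, methyl-bearing carbon of 25 and the neighbouring ketene carbon to the methoxy-bearing carbon in a [2+2] cycloaddition, which gives vinylcyclobutenone 27 and with it the a2–a3 and a4–a5 bonds. A second four-electron ring opening gives dienylketene 28, whose thermal disrotatory six-electron electrocyclization closes ring A as cyclohexadienone 29 by re-forming the a1–a2 bond, and tautomerization gives phenol 30. The closest known reaction type is the Danheiser benzannulation of cyclobutenones with alkoxyalkynes to resorcinol monoethers. No stereocentre is created: the racemic centre of 22 and the transient sp3 centres of 27 and 29 all end as aromatic carbons. The selectivity needed is the orientation of the [2+2] step, and the polarization of the ynol ether by its methoxy group secures it, so that methyl lands at a3 beside the new hydroxyl and methoxy at a4, while tert-butoxy stays at a6 and hydrogen at a5. Benzyl ethers, the methyl ether and the aryl ketones are inert to neutral heating, excess 25 keeps the cycloaddition ahead of self-reaction of 26, and the carbonate/methanol treatment would cleave any aryl ester formed by acylation of 30 by a ketene.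

Step 13
Reactants: 30 3-tert-butoxy-5-methoxy-6-methyl-2-(ArCH2)phenol
Product: 31 5-methoxy-4-methyl-2-(ArCH2)benzene-1,3-diol
Conditions: HCl (4 M in dioxane), CH2Cl2, 0 °C; evaporate
Reagents that add atoms: none
Why: Acidolysis of an electron-rich aryl tert-butyl ether by ionization; chloride captures the tert-butyl cation as a volatile alkyl chloride that is removed before any Lewis acid is present, which protects the free carbon a5, and benzyl and methyl ethers are stable at this temperature.

Step 14
Reactants: 31 5-methoxy-4-methyl-2-(ArCH2)benzene-1,3-diol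
Product: 33 1-[2,4-dihydroxy-6-methoxy-5-methyl-3-(ArCH2)phenyl]butan-1-one, via ketiminium chloride 32 (not isolated)
Conditions: PrCN, ZnCl2, HCl (g), Et2O, 0 °C; then H2O–THF, 50 °C
Reagents that add atoms: butanenitrile, CCCC#N; water, O
Why: Houben–Hoesch acylation, in which the nitrilium electrophile attacks a5, the only ring CH in the molecule, activated by two hydroxyls and a methoxy group; the reaction is C-selective on phloroglucinol-type rings and runs at 0 °C under conditions that aryl benzyl ethers tolerate, and hydrolysis of 32 gives the ketone.

Step 15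
Reactants: 33 1-[2,4-dihydroxy-6-methoxy-5-methyl-3-(ArCH2)phenyl]butan-1-one
Product: 34 1-[3-[(3-butanoyl-2,6-dihydroxy-4-methoxy-5-methylphenyl)methyl]-5-[(3-butanoyl-2,4-dihydroxy-6-methoxy-5-methylphenyl)methyl]-2,4,6-trihydroxyphenyl]butan-1-one
Conditions: H2 (1 atm), Pd/C, EtOAc–MeOH, rt
Reagents that add atoms: none
Why: Hydrogenolysis of the five benzyl ethers in neutral medium; the ortho-oxygenated aryl ketones and the diarylmethane bridges are not reduced under these conditions, and no acid or base touches the free trimer.

## Compound list

1 | 2,4,6-trihydroxytoluene | Cc1c(O)cc(O)cc1O | starting material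
2 | 1-(2,4,6-trihydroxy-3-methylphenyl)butan-1-one | CCCC(=O)c1c(O)c(C)c(O)cc1O | intermediate
3 | 1-(2,6-dihydroxy-4-methoxy-3-methylphenyl)butan-1-one | CCCC(=O)c1c(O)c(C)c(OC)cc1O | intermediate
4 | 1-{3-[(dimethylamino)methyl]-2,6-dihydroxy-4-methoxy-5-methylphenyl}butan-1-one | CCCC(=O)c1c(O)c(C)c(OC)c(CN(C)C)c1O | intermediate
5 | phloroglucinol | Oc1cc(O)cc(O)c1 | starting material
6 | 1-(2,4,6-trihydroxyphenyl)butan-1-one | CCCC(=O)c1c(O)cc(O)cc1O | intermediate
7 | acrylic acid | C=CC(=O)O | starting material
8 | 3-(3-butanoyl-2,4,6-trihydroxyphenyl)propanoic acid | CCCC(=O)c1c(O)cc(O)c(CCC(=O)O)c1O | intermediate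
9 | 6-butanoyl-5,7-dihydroxychroman-2-one | CCCC(=O)c1c(O)cc2OC(=O)CCc2c1O | intermediate
10 | [(3-butanoyl-2,4-dihydroxy-6-methoxy-5-methylphenyl)methyl]trimethylammonium iodide | CCCC(=O)c1c(O)c(C)c(OC)c(C[N+](C)(C)C)c1O.[I-] | intermediate
11 | 2-butanoyl-3-hydroxy-5-methoxy-4-methyl-6-methylidenecyclohexa-2,4-dien-1-one | C=C1C(=O)C(C(=O)CCC)=C(O)C(C)=C1OC | intermediate
12 | 6-butanoyl-8-[(3-butanoyl-2,4-dihydroxy-6-methoxy-5-methylphenyl)methyl]-5,7-dihydroxychroman-2-one | CCCC(=O)c1c(O)c(Cc2c(O)c(C(=O)CCC)c(O)c(C)c2OC)c2OC(=O)CCc2c1O | intermediate
13 | benzyl 3-Ar-propanoate | O=C(OCc1ccccc1)CCc1c(OCc2ccccc2)c(C(=O)CCC)c(OCc2ccccc2)c(Cc2c(OCc3ccccc3)c(C(=O)CCC)c(OCc3ccccc3)c(C)c2OC)c1OCc1ccccc1 | intermediate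
14 | 3-Ar-propanoic acid | OC(=O)CCc1c(OCc2ccccc2)c(C(=O)CCC)c(OCc2ccccc2)c(Cc2c(OCc3ccccc3)c(C(=O)CCC)c(OCc3ccccc3)c(C)c2OC)c1OCc1ccccc1 | intermediate
15 | tert-butyl vinyl ether | C=COC(C)(C)C | starting material
16 | 1,2-dibromo-1-tert-butoxyethane (racemic) | BrCC(Br)OC(C)(C)C | intermediate
17 | (Z)-1-bromo-2-tert-butoxyethene | Br/C=C\OC(C)(C)C | intermediate
18 | sodium 2-tert-butoxyethyn-1-ide | [Na+].[C-]#COC(C)(C)C | intermediate
19 | tert-butoxyethyne | C#COC(C)(C)C | intermediate
20 | 3-Ar-propanoyl chloride | ClC(=O)CCc1c(OCc2ccccc2)c(C(=O)CCC)c(OCc2ccccc2)c(Cc2c(OCc3ccccc3)c(C(=O)CCC)c(OCc3ccccc3)c(C)c2OC)c1OCc1ccccc1 | intermediate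
21 | 3-Ar-prop-1-en-1-one (ketene) | O=C=CCc1c(OCc2ccccc2)c(C(=O)CCC)c(OCc2ccccc2)c(Cc2c(OCc3ccccc3)c(C(=O)CCC)c(OCc3ccccc3)c(C)c2OC)c1OCc1ccccc1 | intermediate
22 | 3-tert-butoxy-4-(ArCH2)cyclobut-2-en-1-one (racemic) | O=C1C=C(OC(C)(C)C)C1Cc1c(OCc2ccccc2)c(C(=O)CCC)c(OCc2ccccc2)c(Cc2c(OCc3ccccc3)c(C(=O)CCC)c(OCc3ccccc3)c(C)c2OC)c1OCc1ccccc1 | intermediate
23 | 2-bromo-1,1-dimethoxypropane (racemic) | CC(Br)C(OC)OC | starting material
24 | 2-bromo-1-methoxyprop-1-ene (mixture of E and Z) | CC(Br)=COC | intermediate
25 | 1-methoxyprop-1-yne | CC#COC | intermediate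
26 | (3Z)-3-tert-butoxy-5-Ar-penta-1,3-dien-1-one | O=C=C/C(OC(C)(C)C)=C/Cc1c(OCc2ccccc2)c(C(=O)CCC)c(OCc2ccccc2)c(Cc2c(OCc3ccccc3)c(C(=O)CCC)c(OCc3ccccc3)c(C)c2OC)c1OCc1ccccc1 | intermediate
27 | 4-[(1Z)-1-tert-butoxy-3-Ar-prop-1-en-1-yl]-3-methoxy-2-methylcyclobut-2-en-1-one (racemic) | O=C1C(C)=C(OC)C1/C(OC(C)(C)C)=C/Cc1c(OCc2ccccc2)c(C(=O)CCC)c(OCc2ccccc2)c(Cc2c(OCc3ccccc3)c(C(=O)CCC)c(OCc3ccccc3)c(C)c2OC)c1OCc1ccccc1 | intermediate
28 | (3E,5Z)-5-tert-butoxy-3-methoxy-2-methyl-7-Ar-hepta-1,3,5-trien-1-one | O=C=C(C)/C(OC)=C\C(OC(C)(C)C)=C\Cc1c(OCc2ccccc2)c(C(=O)CCC)c(OCc2ccccc2)c(Cc2c(OCc3ccccc3)c(C(=O)CCC)c(OCc3ccccc3)c(C)c2OC)c1OCc1ccccc1 | intermediate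
29 | 5-tert-butoxy-3-methoxy-2-methyl-6-(ArCH2)cyclohexa-2,4-dien-1-one (racemic) | O=C1C(C)=C(OC)C=C(OC(C)(C)C)C1Cc1c(OCc2ccccc2)c(C(=O)CCC)c(OCc2ccccc2)c(Cc2c(OCc3ccccc3)c(C(=O)CCC)c(OCc3ccccc3)c(C)c2OC)c1OCc1ccccc1 | intermediate
30 | 3-tert-butoxy-5-methoxy-6-methyl-2-(ArCH2)phenol | CCCC(=O)c1c(OCc2ccccc2)c(Cc2c(O)c(C)c(OC)cc2OC(C)(C)C)c(OCc2ccccc2)c(Cc2c(OCc3ccccc3)c(C(=O)CCC)c(OCc3ccccc3)c(C)c2OC)c1OCc1ccccc1 | intermediate
31 | 5-methoxy-4-methyl-2-(ArCH2)benzene-1,3-diol | CCCC(=O)c1c(OCc2ccccc2)c(Cc2c(O)c(C)c(OC)cc2O)c(OCc2ccccc2)c(Cc2c(OCc3ccccc3)c(C(=O)CCC)c(OCc3ccccc3)c(C)c2OC)c1OCc1ccccc1 | intermediate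
32 | 1-[2,4-dihydroxy-6-methoxy-5-methyl-3-(ArCH2)phenyl]butan-1-iminium chloride | CCCC(=O)c1c(OCc2ccccc2)c(Cc2c(O)c(C)c(OC)c(C(=[NH2+])CCC)c2O)c(OCc2ccccc2)c(Cc2c(OCc3ccccc3)c(C(=O)CCC)c(OCc3ccccc3)c(C)c2OC)c1OCc1ccccc1.[Cl-] | intermediate
33 | 1-[2,4-dihydroxy-6-methoxy-5-methyl-3-(ArCH2)phenyl]butan-1-one | CCCC(=O)c1c(OCc2ccccc2)c(Cc2c(O)c(C)c(OC)c(C(=O)CCC)c2O)c(OCc2ccccc2)c(Cc2c(OCc3ccccc3)c(C(=O)CCC)c(OCc3ccccc3)c(C)c2OC)c1OCc1ccccc1 | intermediate
34 | 1-[3-[(3-butanoyl-2,6-dihydroxy-4-methoxy-5-methylphenyl)methyl]-5-[(3-butanoyl-2,4-dihydroxy-6-methoxy-5-methylphenyl)methyl]-2,4,6-trihydroxyphenyl]butan-1-one | CCCC(=O)c1c(O)c(Cc2c(O)c(C)c(OC)c(C(=O)CCC)c2O)c(O)c(Cc2c(O)c(C(=O)CCC)c(O)c(C)c2OC)c1O | target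

## Step count and least certain steps

Total step count: 15. Longest linear sequence: 10 steps (1, 2, 3, 6, 7, 10, 12, 13, 14, 15).

Step 12 (key step). The most likely failure is consumption of vinylketene 26 before it meets 25, by dimerization or by acylation of phenol already formed, because its ketene carbon carries only hydrogen. The cascade may also stall at 27, or the enol ether may lose isobutene thermally. The fallback exchanges the roles of the two oxygenated partners, so that the a5–a6 and a3–a4 bonds are formed instead. It sets out from 18 and 14 and comes back at 31. Methylation of 18 in liquid ammonia with MeI should give 1-tert-butoxyprop-1-yne F1. Ketene 21, generated from 14 as in step 10, should add F1 to give 3-tert-butoxy-2-methyl-4-(ArCH2)cyclobut-2-en-1-one F2, whose vinylketene has a methyl group on the ketene carbon and is less prone to self-reaction. Heating F2 with the unhindered methoxyethyne F3 (from chloroacetaldehyde dimethyl acetal and NaNH2) should give 3-tert-butoxy-5-methoxy-4-methyl-2-(ArCH2)phenol F4, and HCl in dioxane would convert F4 into 31.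

Step 10. The most likely failure is that dimerization of aldoketene 21 and thermal fragmentation of the terminal ynol ether outrun the cycloaddition. Acid chloride 20 may also lactonize onto a neighbouring benzyloxy group with loss of the benzyl group. The fallback avoids ketene chemistry altogether and joins a preformed ring A by classical phloroglucinol chemistry. It sets out from 2, 6 and 4 and comes back at 34. Twofold benzylation of 2 (BnBr, K2CO3) at the para hydroxyl and at the less hindered ortho hydroxyl should give 1-[4,6-bis(benzyloxy)-2-hydroxy-3-methylphenyl]butan-1-one F5. Methylation of the remaining hydroxyl (MeI, K2CO3, DMF) gives 1-[4,6-bis(benzyloxy)-2-methoxy-3-methylphenyl]butan-1-one F6, and hydrogenolysis gives 1-(4,6-dihydroxy-2-methoxy-3-methylphenyl)butan-1-one F7. A Mannich reaction gives 1-{3-[(dimethylamino)methyl]-2,4-dihydroxy-6-methoxy-5-methylphenyl}butan-1-one F8. Heating F8 with an excess of 6 in dioxane gives 1-[3-[(3-butanoyl-2,6-dihydroxy-4-methoxy-5-methylphenyl)methyl]-2,4,6-trihydroxyphenyl]butan-1-one F9, and heating F9 with 4 gives 34. The weak point of this detour is the site selectivity of the second benzylation.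

Step 6. The most likely failure is self-condensation of quinone methide 11 or O-alkylation, because the free carbon of 9 is deactivated by the lactone oxygen; partial opening of the lactone is also possible. The fallback reverses the order of union and side-chain introduction. It sets out from 4 and 6 and comes back at 12. Heating free Mannich base 4 with an excess of 6, where no lactone is present and no quaternization is needed, should give 1-[3-[(3-butanoyl-2,4-dihydroxy-6-methoxy-5-methylphenyl)methyl]-2,4,6-trihydroxyphenyl]butan-1-one F10. Hydroarylation of acrylic acid by F10 under the conditions of step 5 then gives 12, at the price of exposing a diarylmethane bridge to the acid catalyst.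

Step 5. The most likely failure is Friedel–Crafts acylation by the acid leading to a chromanone-type closure in place of conjugate addition, along with double addition or polymerization of acrylic acid. The fallback builds the same chain from one-carbon and two-carbon units. It sets out from 6 and comes back at 9. Three-component Knoevenagel–Michael condensation of 6 with CH2O and Meldrum's acid (piperidinium acetate, MeCN) should give 5-[(3-butanoyl-2,4,6-trihydroxyphenyl)methyl]-2,2-dimethyl-1,3-dioxane-4,6-dione F11, which on heating in pyridine lactonizes with loss of acetone and CO2 to give 9.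

Step 14. The most likely failure is cleavage of benzyl ethers beside carbonyl groups or acid-induced breaking of the ring A bridge under HCl and ZnCl2, or incomplete hydrolysis of 32. The fallback acylates a fully protected ring with a metal-free mixed anhydride. It sets out from 31 and comes back at 34. Benzylation of both phenols (BnBr, K2CO3, DMF) should give 1,3-bis(benzyloxy)-5-methoxy-4-methyl-2-(ArCH2)benzene F12. Friedel–Crafts acylation with butanoic acid and (CF3CO)2O in CH2Cl2 at 0 °C gives 1-[2,4-bis(benzyloxy)-6-methoxy-5-methyl-3-(ArCH2)phenyl]butan-1-one F13, the same compound as A6, and hydrogenolysis of its seven benzyl ethers gives 34.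

## Further compounds

F1 | step 12 | 1-tert-butoxyprop-1-yne | CC#COC(C)(C)C
F2 | step 12 | 3-tert-butoxy-2-methyl-4-(ArCH2)cyclobut-2-en-1-one (racemic) | O=C1C(C)=C(OC(C)(C)C)C1Cc1c(OCc2ccccc2)c(C(=O)CCC)c(OCc2ccccc2)c(Cc2c(OCc3ccccc3)c(C(=O)CCC)c(OCc3ccccc3)c(C)c2OC)c1OCc1ccccc1
F3 | step 12 | methoxyethyne | C#COC
F4 | step 12 | 3-tert-butoxy-5-methoxy-4-methyl-2-(ArCH2)phenol | CCCC(=O)c1c(OCc2ccccc2)c(Cc2c(OC(C)(C)C)c(C)c(OC)cc2O)c(OCc2ccccc2)c(Cc2c(OCc3ccccc3)c(C(=O)CCC)c(OCc3ccccc3)c(C)c2OC)c1OCc1ccccc1
F5 | step 10 | 1-[4,6-bis(benzyloxy)-2-hydroxy-3-methylphenyl]butan-1-one | CCCC(=O)c1c(O)c(C)c(OCc2ccccc2)cc1OCc1ccccc1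
F6 | step 10 | 1-[4,6-bis(benzyloxy)-2-methoxy-3-methylphenyl]butan-1-one | CCCC(=O)c1c(OC)c(C)c(OCc2ccccc2)cc1OCc1ccccc1
F7 | step 10 | 1-(4,6-dihydroxy-2-methoxy-3-methylphenyl)butan-1-one | CCCC(=O)c1c(OC)c(C)c(O)cc1O
F8 | step 10 | 1-{3-[(dimethylamino)methyl]-2,4-dihydroxy-6-methoxy-5-methylphenyl}butan-1-one | CCCC(=O)c1c(OC)c(C)c(O)c(CN(C)C)c1O
F9 | step 10 | 1-[3-[(3-butanoyl-2,6-dihydroxy-4-methoxy-5-methylphenyl)methyl]-2,4,6-trihydroxyphenyl]butan-1-one | CCCC(=O)c1c(O)cc(O)c(Cc2c(O)c(C)c(OC)c(C(=O)CCC)c2O)c1O
F10 | step 6 | 1-[3-[(3-butanoyl-2,4-dihydroxy-6-methoxy-5-methylphenyl)methyl]-2,4,6-trihydroxyphenyl]butan-1-one | CCCC(=O)c1c(O)cc(O)c(Cc2c(O)c(C(=O)CCC)c(O)c(C)c2OC)c1O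
F11 | step 5 | 5-[(3-butanoyl-2,4,6-trihydroxyphenyl)methyl]-2,2-dimethyl-1,3-dioxane-4,6-dione | CCCC(=O)c1c(O)cc(O)c(CC2C(=O)OC(C)(C)OC2=O)c1O
F12 | step 14 | 1,3-bis(benzyloxy)-5-methoxy-4-methyl-2-(ArCH2)benzene | CCCC(=O)c1c(OCc2ccccc2)c(Cc2c(OCc3ccccc3)c(C)c(OC)cc2OCc2ccccc2)c(OCc2ccccc2)c(Cc2c(OCc3ccccc3)c(C(=O)CCC)c(OCc3ccccc3)c(C)c2OC)c1OCc1ccccc1
F13 | step 14 | 1-[2,4-bis(benzyloxy)-6-methoxy-5-methyl-3-(ArCH2)phenyl]butan-1-one | CCCC(=O)c1c(OCc2ccccc2)c(Cc2c(OCc3ccccc3)c(C)c(OC)c(C(=O)CCC)c2OCc2ccccc2)c(OCc2ccccc2)c(Cc2c(OCc3ccccc3)c(C(=O)CCC)c(OCc3ccccc3)c(C)c2OC)c1OCc1ccccc1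
A1 | alternative 1 | penta-O-benzyl trimer skeleton with SiMe3 at a5 and b3 and trifluoromethanesulfonyloxy at a6 and b4 | CCCC(=O)c1c(OCc2ccccc2)c(Cc2c(OCc3ccccc3)c(C)c(OC)c([Si](C)(C)C)c2OS(=O)(=O)C(F)(F)F)c(OCc2ccccc2)c(Cc2c(OCc3ccccc3)c([Si](C)(C)C)c(OS(=O)(=O)C(F)(F)F)c(C)c2OC)c1OCc1ccccc1
A2 | alternative 1 | butanoic acid | CCCC(=O)O
A3 | alternative 1 | target as its five benzyl ethers with a6-OH and b4-OH free | CCCC(=O)c1c(OCc2ccccc2)c(Cc2c(OCc3ccccc3)c(C)c(OC)c(C(=O)CCC)c2O)c(OCc2ccccc2)c(Cc2c(OCc3ccccc3)c(C(=O)CCC)c(O)c(C)c2OC)c1OCc1ccccc1
A4 | alternative 2 | 2,4,6-trifluoro-3,5-bis(arylmethyl)butyrophenone with both side rings as bis(benzyl ethers) | CCCC(=O)c1c(F)c(Cc2c(OCc3ccccc3)c(C)c(OC)c(C(=O)CCC)c2OCc2ccccc2)c(F)c(Cc2c(OCc3ccccc3)c(C(=O)CCC)c(OCc3ccccc3)c(C)c2OC)c1F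
A5 | alternative 2 | sodium benzyloxide | [Na+].[O-]Cc1ccccc1
A6 | alternative 2 | target as its hepta-O-benzyl ether | CCCC(=O)c1c(OCc2ccccc2)c(Cc2c(OCc3ccccc3)c(C)c(OC)c(C(=O)CCC)c2OCc2ccccc2)c(OCc2ccccc2)c(Cc2c(OCc3ccccc3)c(C(=O)CCC)c(OCc3ccccc3)c(C)c2OC)c1OCc1ccccc1
A7 | alternative 3 | methyl 2,4-bis(arylmethyl)-3,5,7-trioxodecanoate with both side rings as bis(benzyl ethers) (mixture of stereoisomers and enol forms) | CCCC(=O)CC(=O)C(Cc1c(OCc2ccccc2)c(C)c(OC)c(C(=O)CCC)c1OCc1ccccc1)C(=O)C(Cc1c(OCc2ccccc2)c(C(=O)CCC)c(OCc2ccccc2)c(C)c1OC)C(=O)OC
A8 | alternative 3 | target with the four side-ring hydroxyls benzylated | CCCC(=O)c1c(O)c(Cc2c(OCc3ccccc3)c(C)c(OC)c(C(=O)CCC)c2OCc2ccccc2)c(O)c(Cc2c(OCc3ccccc3)c(C(=O)CCC)c(OCc3ccccc3)c(C)c2OC)c1O
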